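All runs were generated by integration with made-up constants, and the scatter is random.

A leftover is where I begin. Summer holds 0.870 equiv of incoming ligand and each starting complex needs two of them to become complex with two exchanged, so the charge leaves 56.5% of its starting complex without the ligand to get there. That leftover, one minus the equivalents of incoming ligand over two, is what I carry from flask to flask, and by this count of the charge incoming ligand is the limiting reagent for the product in summer.

| flask | starting complex | incoming ligand | leaving ligand | protic impurity | remark | time |
|---|---|---|---|---|---|---|
| north-east | 10 mM | 1.3 equiv | 1.7 equiv (fed, over 15 min) | 2 mM | run made earlier |  |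
| south-west | 10 mM | 1.3 equiv | 2.8 equiv (fed, over 15 min) | 2 mM | run made earlier |  |
| south | 10 mM | 1.3 equiv | 4.9 equiv (fed, over 15 min) | 2 mM | run made earlier |  |
| east | 10 mM | 1.3 equiv | 5 equiv (fed, over 15 min) | 2.7 mM | run made earlier |  |
| noon | 10 mM | 3.90 equiv | 1.70 equiv (fed, over 15 min) | 2.00 mM |  | 1.0 h |
| spring | 30 mM | 1.30 equiv | 5.00 equiv (fed, over 4.0 min) | 2.00 mM |  | 1.0 h |
| summer | 15 mM | 0.870 equiv | 5.00 equiv (fed, over 15 min) | 2.00 mM |  | 1.0 h |
| winter | 10 mM | 1.30 equiv | 5.00 equiv (fed, over 15 min) | 2.00 mM |  | 1.0 h |
| dusk | 10 mM | 0.870 equiv | 5.00 equiv (fed, over 5.0 min) | 2.00 mM |  | 1.0 h |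
| dawn | 6.0 mM | 1.30 equiv | 5.00 equiv (fed, over 15 min) | 3.00 mM |  | 1.0 h |

| run | time / min | complex with two exchanged / % |
|---|---|---|
| north-east | 12.0 | 47.5 |
| north-east | 25.0 | 49.4 |
| north-east | 40.0 | 49.0 |
| north-east | 50.0 | 47.3 |
| north-east | 60.0 | 45.5 |
| south-west | 5.00 | 35.6 |
| south-west | 15.0 | 48.1 |
| south-west | 30.0 | 47.4 |
| south-west | 40.0 | 44.6 |
| south-west | 60.0 | 43.1 |
| south | 5.00 | 37.5 |
| south | 10.0 | 45.1 |
| south | 15.0 | 46.0 |
| south | 30.0 | 43.8 |
| south | 60.0 | 37.9 |
| east | 5.00 | 37.3 |
| east | 10.0 | 45.1 |
| east | 15.0 | 46.1 |
| east | 30.0 | 42.4 |
| east | 60.0 | 38.2 |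

(readings scatter by 1 percentage point)

- in percentages every species weighs as the starting complex in it: one side product counts as two
- candidate steps: starting complex + incoming ligand <-> leaving ligand + complex with one exchanged; complex with one exchanged + incoming ligand <-> leaving ligand + complex with two exchanged; starting complex + complex with two exchanged -> side product; protic impurity + starting complex -> quenched substrate
- no earlier run changes the charge of incoming ligand; that part of a forecast is a guess

1. all flasks from highest to lowest amount of complex with two exchanged, in percent of the starting complex charged, at 1.0 h (noon / spring / summer / winter / dusk / dawn)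
2. the same order at 6.0 min (noon / spring / summer / winter / dusk / dawn)
3. the amount of complex with two exchanged, in percent of the starting complex charged of the flask you put first, at 1.0 h
4. the amount of complex with two exchanged, in percent of the starting complex charged of the flask you put last, at 1.0 h

What does the leftover allow at each charge? Winter, spring, dawn and the earlier runs, at 1.30 equiv, leave 35.0%, so complex with two exchanged can't pass 65.0% there. Dusk has the equivalents of summer, and both are held under 43.5%. Noon, with 3.90 equiv, holds more than the two equivalents needed and has no leftover.

How much of that ceiling do the readings reach by the end? The north-east run reads 45.5% at 60.0 min, a share of 70.0%, while the south run, with more leaving ligand, reads 37.9% at 60.0 min, a lower share of 58.3%, and each carries the scatter of 1 percentage point.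

What follows for the lowest flasks? Carrying the south share to the ceiling of summer is my guess, since no earlier run changes the ligand charge, and it gives 25.4%. So my own order at 1.0 h has noon first, the flasks at 1.30 equiv in the middle, and dusk and summer last, and my reckoning doesn't separate the flasks within each group.

The forecast gives noon > dawn > winter > spring > dusk > summer at 1.0 h and noon > spring > winter > summer > dawn > dusk at 6.0 min, with noon at 78% and summer, called “ligand-starved, with excess starting complex destroying product”, at 14%, which is lower than my figure.

The flasks give noon > dawn > winter > spring > dusk > summer at 1.0 h and noon > spring > winter > dawn > summer > dusk at 6.0 min, with noon at 93.2% and summer at 19.7%.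

    starting complex + incoming ligand ⇌ leaving ligand + complex with one exchanged (K = 5.20, k = 39.0 M⁻¹ min⁻¹)
    complex with one exchanged + incoming ligand ⇌ leaving ligand + complex with two exchanged (K = 170, k = 55.0 M⁻¹ min⁻¹)
    starting complex + complex with two exchanged → side product (k = 1.60 M⁻¹ min⁻¹)
    protic impurity + starting complex → quenched substrate (k = 21.0 M⁻¹ min⁻¹)

Summer's 19.7% is 45.3% of its ceiling of 43.5%, below the south share I carried over. The main reason for so low a figure is the falling level of incoming ligand: with that level held at its charge, summer gives 71.0%, more than the ceiling.

A neighbour of summer with 1.20 equiv of leaving ligand keeps the same incoming ligand, so its leftover stays 56.5%, and the north-east share, read at 1.7 equiv of leaving ligand, gives an estimate of 30.4%. Computed, that neighbour holds 23.8% of complex with two exchanged at 1.0 h.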